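The south-west flask, which starts with 0.100 M of G on top of the north-east charge, makes G about as fast as the north-east flask: at 4.2 h the G made reads 0.122 M in the south-west flask against 0.1228 M in the north-east flask. Added G therefore shows no visible brake in these readings.

in all of them: Q 0.200 M; Z 0.160 M; E 0.0160 M

| run | G | time |
|---|---|---|
| north-east |  |  |
| south-west | 0.100 M |  |
| north |  | 17 h |

| run | time / h | [G] / M |
|---|---|---|
| north-east run | 0.17 | 0.0282 |
| north-east run | 0.27 | 0.0421 |
| north-east run | 0.42 | 0.0556 |
| north-east run | 0.67 | 0.0735 |
| north-east run | 1.1 | 0.0920 |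
| north-east run | 1.7 | 0.1057 |
| north-east run | 2.7 | 0.1161 |
| north-east run | 4.2 | 0.1228 |
| south-west run | 0.17 | 0.1282 |
| south-west run | 0.27 | 0.1407 |
| south-west run | 0.42 | 0.1554 |
| south-west run | 0.67 | 0.1738 |
| south-west run | 1.1 | 0.1925 |
| south-west run | 1.7 | 0.2052 |
| south-west run | 2.7 | 0.2172 |
| south-west run | 4.2 | 0.2218 |

(readings scatter by 6 × 10⁻⁴ M)

- G in the north run at 17 h, as a share of the Q charged

- Overall: Q + Z -> G, with E as catalyst.
- Constant volume, constant temperature.
- The analysis sees a species whether free or bound.

Each turn takes one Q and one Z, and Z is charged at 0.160 M against 0.200 M of Q, so Z is the limiting reagent. The north flask has the north-east charge, and its reagent ceiling, the Z charged over the Q charged, is 80.0%.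

The north-east flask slows well under that ceiling. Its last reading is 61.4% of the Q charged, and its hourly gain drops from 0.0104 M h⁻¹ over the last interval but one to 0.00447 M h⁻¹ over the last. If that decline continues at its read pace of 0.676 h⁻¹, the tail adds 0.00398 M, and this reckoning puts the north flask at 63.4%.

The forecast says 64.5%, which is 1.1 percentage points above that reckoning, and its ground is “The catalyst is therefore dying”.

The north flask gives 62.7% at 17 h, and the forecast stands right within its margin.

    2 E ⇌ E2, settled at all times (278.0 M⁻¹)
    E2 + Q + Z → G + E2 (1552 M⁻² h⁻¹)
    2 Z ⇌ Z2, settled at all times (1.780 M⁻¹)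
    2 Z → Wa (3.107 M⁻¹ h⁻¹)

That result lies 17 points under the ceiling, and 0.0346 M of the Z charged has not become G. The cause is the conversion of Z into Wa: the north flask without that step reaches 80.0%, the ceiling itself, against 62.7% with it. The ceiling counts G made, so the south-west flask is measured without its added G: at 4.2 h the G it has made reads 60.9% of the Q charged, 19 points under the same ceiling.

The earlier runs and the new flask come from a simulation with constants of no real substance.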